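**Retrosynthetic overview** (ring numbering: C1 = ketone, C2 = C–N, C4 = quaternary carbinol, C5 = CHOH; C7′ = triene carbon on C4)
1. Last step: SmI2 opening of a syn C5–C6 oxirane in an epoxy-enone reveals the cis-4,5-diol; the triene is closed by a vinylogous HWE between a C4-bound γ-hydroxy enal and the C5N phosphonocrotonamide.
2. Key C4–C7′ bond: 1,2-addition of (E)-3-lithioacrolein diethyl acetal to the ketone of an enantioenriched epoxy quinone monoketal, anti to the oxirane. The reagent is a β-formylvinyl anion (unsaturated homoenolate, d3) whose donor carbon is the normally electrophilic enal β-carbon.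
3. Epoxy monoketal: Wynberg phase-transfer epoxidation of the quinone monoketal from PhI(OAc)2 dearomatisation of a 2,5-dimethoxyanilide. The anilide comes from cross-metathesis of N-(2,5-dimethoxyphenyl)acrylamide with (3R,5S)-3,5-dimethylnon-1-ene (two lithiation–borylations, Matteson, Zweifel).
4. Rings: no carbocycle is built. The cyclohexenone is the dearomatised aniline ring and the cyclopentenone is cyclopentane-1,3-dione; the only ring formed is the oxirane (step 8), opened in the last step.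

Assumption: N-benzylcinchoninium chloride is taken as the Wynberg catalyst that gives the (1R,6S)-epoxide of step 8; should it give the other diastereomer, the pseudo-enantiomeric N-benzylcinchonidinium chloride is used.

**Route**

Step 1
Reactants: 1 butylboronic acid pinacol ester; 2 ethyl 2,4,6-triisopropylbenzoate
Product: 5 (S)-2-(hexan-2-yl)-4,4,5,5-tetramethyl-1,3,2-dioxaborolane, via lithiated carbenoid 3 (not isolated), via boronate complex 4 (not isolated)
Conditions: 2, s-BuLi, (+)-sparteine, Et2O, −78 °C, 5 h; then 1, −78 °C → reflux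
Reagents that add atoms: none
Why: Sparteine-mediated deprotonation gives a configurationally stable (R)-α-oxyalkyllithium that is borylated with retention and undergoes 1,2-metallate rearrangement with inversion (Aggarwal lithiation–borylation), setting the later C6 methyl centre of the acyl chain (er about 97:3).

Step 2
Reactants: 5 (S)-2-(hexan-2-yl)-4,4,5,5-tetramethyl-1,3,2-dioxaborolane
Product: 7 (R)-4,4,5,5-tetramethyl-2-(2-methylhexyl)-1,3,2-dioxaborolane, via chloromethyl boronate 6 (not isolated)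
Conditions: BrCH2Cl, n-BuLi, THF, −78 °C → rt
Reagents that add atoms: bromochloromethane ClCBr
Why: Matteson homologation with in situ LiCH2Cl inserts CH2 by 1,2-migration with retention at the migrating stereocentre (the descriptor changes only through CIP priorities).

Step 3
Reactants: 7 (R)-4,4,5,5-tetramethyl-2-(2-methylhexyl)-1,3,2-dioxaborolane; 2 ethyl 2,4,6-triisopropylbenzoate
Product: 10 4,4,5,5-tetramethyl-2-[(2R,4S)-4-methyloctan-2-yl]-1,3,2-dioxaborolane, via lithiated carbenoid 8 (not isolated), via boronate complex 9 (not isolated)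
Conditions: 2, s-BuLi, (−)-sparteine, Et2O, −78 °C, 5 h; then 7, −78 °C → reflux
Reagents that add atoms: none
Why: A second reagent-controlled lithiation–borylation, now with the (S)-carbenoid, sets the later C4 methyl centre as R and gives the anti-1,3-dimethyl array (dr about 94:6, upgraded by crystallisation of anilide 17).

Step 4
Reactants: 10 4,4,5,5-tetramethyl-2-[(2R,4S)-4-methyloctan-2-yl]-1,3,2-dioxaborolane
Product: 13 (3R,5S)-3,5-dimethylnon-1-ene, via vinyl boronate 11 (not isolated), via iodo boronic ester 12 (not isolated)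
Conditions: CH2=CHMgBr, THF–DMSO, rt; then I2, NaOMe, MeOH, 0 °C → rt
Reagents that add atoms: vinylmagnesium bromide C=C[Mg]Br
Why: Zweifel olefination: iodine-triggered 1,2-migration of the secondary alkyl group with retention, then anti boron–iodine elimination, gives the terminal alkene without touching either stereocentre.

Step 5
Reactants: 14 2,5-dimethoxyaniline; 15 acryloyl chloride
Product: 16 N-(2,5-dimethoxyphenyl)prop-2-enamide
Conditions: Et3N, CH2Cl2, 0 °C
Reagents that add atoms: none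
Why: Simple N-acylation of the aniline with an acid chloride (amide formation).

Step 6
Reactants: 13 (3R,5S)-3,5-dimethylnon-1-ene; 16 N-(2,5-dimethoxyphenyl)prop-2-enamide
Product: 17 (2E,4R,6S)-N-(2,5-dimethoxyphenyl)-4,6-dimethyldec-2-enamide
Conditions: Hoveyda–Grubbs II (5 mol%), CH2Cl2, 40 °C, 16 in two-fold excess
Reagents that add atoms: none
Why: Olefin cross-metathesis of an α-branched terminal alkene with an electron-poor acrylamide is selective for the cross product and gives the E-enamide with loss of ethene.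

Step 7
Reactants: 17 (2E,4R,6S)-N-(2,5-dimethoxyphenyl)-4,6-dimethyldec-2-enamide
Product: 18 (2E,4R,6S)-N-(6,6-dimethoxy-3-oxocyclohexa-1,4-dien-1-yl)-4,6-dimethyldec-2-enamide
Conditions: PhI(OAc)2, MeOH, 0 °C → rt
Reagents that add atoms: methanol CO
Why: Hypervalent-iodine oxidative dearomatisation of the p-dimethoxy anilide: methanol adds at the methoxy-bearing carbon ortho to the amide and the para methoxy group is O-demethylated, giving the 3-amido quinone monoketal regioselectively, as in the known manumycin-type syntheses.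

Step 8
Reactants: 18 (2E,4R,6S)-N-(6,6-dimethoxy-3-oxocyclohexa-1,4-dien-1-yl)-4,6-dimethyldec-2-enamide
Product: 19 (2E,4R,6S)-N-[(1R,6S)-5,5-dimethoxy-2-oxo-7-oxabicyclo[4.1.0]hept-3-en-4-yl]-4,6-dimethyldec-2-enamide
Conditions: t-BuOOH, aq NaOH, N-benzylcinchoninium chloride (10 mol%), toluene, 0 °C → rt
Reagents that add atoms: tert-butyl hydroperoxide CC(C)(C)OO
Why: Weitz–Scheffer nucleophilic epoxidation under Wynberg chiral phase-transfer catalysis attacks only the unsubstituted enone C=C (the amido-substituted one is a deactivated vinylogous imide), and the cinchona ion pair selects the diastereotopic face to set both oxirane carbons (about 90% de expected, raised by recrystallisation).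

Step 9
Reactants: 20 3,3-diethoxyprop-1-yne
Product: 21 tributyl[(1E)-3,3-diethoxyprop-1-en-1-yl]stannane
Conditions: Bu3SnH, AIBN (cat.), 80 °C; chromatography
Reagents that add atoms: tributyltin hydride CCCC[SnH](CCCC)CCCC
Why: Radical hydrostannation of the terminal alkyne places tin at the terminus and equilibrates to the E-vinylstannane, which is separated from residual Z isomer.

Step 10
Reactants: 21 tributyl[(1E)-3,3-diethoxyprop-1-en-1-yl]stannane; 19 (2E,4R,6S)-N-[(1R,6S)-5,5-dimethoxy-2-oxo-7-oxabicyclo[4.1.0]hept-3-en-4-yl]-4,6-dimethyldec-2-enamide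
Product: 24 (2E,4R,6S)-N-[(1S,5S,6R)-5-hydroxy-2-oxo-5-[(1E)-3-oxoprop-1-en-1-yl]-7-oxabicyclo[4.1.0]hept-3-en-3-yl]-4,6-dimethyldec-2-enamide, via vinyllithium 22 (not isolated), via ketal adduct 23 (not isolated)
Conditions: 21 (3.3 equiv), n-BuLi (3.0 equiv), THF, −78 °C; then 19, −78 °C; NH4Cl; then K10 clay, wet CH2Cl2, rt
Reagents that add atoms: water O
Why: Sn–Li exchange gives (E)-3-lithioacrolein diethyl acetal, a β-formylvinyl anion (unsaturated homoenolate) equivalent whose donor carbon is the normally electrophilic enal β-carbon; after one equivalent is spent on the amide NH it adds 1,2 to the ketone carbon anti to the oxirane, setting C4 as S with OH syn to the epoxide, and K10 then hydrolyses both acetals (reversed-polarity 1,2-addition, acetal hydrolysis).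

Step 11
Reactants: 25 cyclopentane-1,3-dione
Product: 26 3-hydroxy-2-nitrocyclopent-2-en-1-one
Conditions: fuming HNO3, Et2O, 0 °C
Reagents that add atoms: nitric acid O[N+](=O)[O-]
Why: Electrophilic nitration of the enolised 1,3-dione at its nucleophilic C2.

Step 12
Reactants: 26 3-hydroxy-2-nitrocyclopent-2-en-1-one
Product: 27 2-amino-3-hydroxycyclopent-2-en-1-one hydrochloride
Conditions: H2 (1 atm), 10% Pd/C, HCl, MeOH, rt
Reagents that add atoms: hydrogen chloride Cl
Why: Catalytic hydrogenation of the nitro group, with the air-sensitive amino enol trapped as its hydrochloride.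

Step 13
Reactants: 28 triethyl 4-phosphonocrotonate
Product: 29 (2E)-4-(diethoxyphosphoryl)but-2-enoic acid
Conditions: LiOH, THF–H2O, 0 °C → rt; then HCl
Reagents that add atoms: lithium hydroxide [Li+].[OH-]
Why: Saponification of the carboxylic ester is much faster than that of the phosphonate esters and leaves the E-alkene in place.

Step 14
Reactants: 29 (2E)-4-(diethoxyphosphoryl)but-2-enoic acid; 27 2-amino-3-hydroxycyclopent-2-en-1-one hydrochloride
Product: 30 diethyl [(2E)-4-[(2-hydroxy-5-oxocyclopent-1-en-1-yl)amino]-4-oxobut-2-en-1-yl]phosphonate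
Conditions: EDC·HCl, HOBt, Et3N, DMF, 0 °C → rt
Reagents that add atoms: none
Why: Carbodiimide/HOBt amide coupling; any O-acylated enol ester rearranges to the more stable N-acyl vinylogous acid.

Step 15
Reactants: 30 diethyl [(2E)-4-[(2-hydroxy-5-oxocyclopent-1-en-1-yl)amino]-4-oxobut-2-en-1-yl]phosphonate; 24 (2E,4R,6S)-N-[(1S,5S,6R)-5-hydroxy-2-oxo-5-[(1E)-3-oxoprop-1-en-1-yl]-7-oxabicyclo[4.1.0]hept-3-en-3-yl]-4,6-dimethyldec-2-enamide
Product: 32 (2E,4R,6S)-N-[(1S,5S,6R)-5-hydroxy-5-[(1E,3E,5E)-7-[(2-hydroxy-5-oxocyclopent-1-en-1-yl)amino]-7-oxohepta-1,3,5-trien-1-yl]-2-oxo-7-oxabicyclo[4.1.0]hept-3-en-3-yl]-4,6-dimethyldec-2-enamide, via phosphonate trianion 31 (not isolated)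
Conditions: 30 (3 equiv), LiHMDS (9 equiv), THF, −78 °C; then 24, −78 → −20 °C; NH4Cl
Reagents that add atoms: none
Why: Vinylogous Horner–Wadsworth–Emmons olefination of the enal (far more reactive than the hindered ring ketone) by the phosphonate-stabilised carbanion forms the central C=C E-selectively and completes the all-E trienamide; the syn hydroxy epoxide cannot undergo Payne rearrangement.

Step 16
Reactants: 32 (2E,4R,6S)-N-[(1S,5S,6R)-5-hydroxy-5-[(1E,3E,5E)-7-[(2-hydroxy-5-oxocyclopent-1-en-1-yl)amino]-7-oxohepta-1,3,5-trien-1-yl]-2-oxo-7-oxabicyclo[4.1.0]hept-3-en-3-yl]-4,6-dimethyldec-2-enamide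
Product: 33 (2E,4R,6S)-N-[(3S,4R)-3,4-dihydroxy-3-[(1E,3E,5E)-7-[(2-hydroxy-5-oxocyclopent-1-en-1-yl)amino]-7-oxohepta-1,3,5-trien-1-yl]-6-oxocyclohex-1-en-1-yl]-4,6-dimethyldec-2-enamide
Conditions: SmI2 (2.2 equiv), THF–MeOH, −90 °C, 10 min; pH 7 buffer
Reagents that add atoms: none
Why: SmI2 reduction of the α,β-epoxy ketone cleaves only the Cα–O bond via the ketyl, and protonation of the samarium enolate gives the β-hydroxy ketone with the C5 carbinol untouched, so the cis-4,5-diol (4S,5R) results while the unsaturated amides are inert at −90 °C (Molander epoxy-ketone reduction).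

**Compound list**

1 | butylboronic acid pinacol ester | CCCCB1OC(C)(C)C(C)(C)O1 | starting material
2 | ethyl 2,4,6-triisopropylbenzoate | CCOC(=O)c1c(C(C)C)cc(C(C)C)cc1C(C)C | starting material
3 | (R)-1-lithioethyl 2,4,6-triisopropylbenzoate, (+)-sparteine complex | [Li][C@H](C)OC(=O)c1c(C(C)C)cc(C(C)C)cc1C(C)C | intermediate
4 | lithium butyl[(1R)-1-(2,4,6-triisopropylbenzoyloxy)ethyl](pinacolato)borate | [Li+].CCCC[B-]1([C@H](C)OC(=O)c2c(C(C)C)cc(C(C)C)cc2C(C)C)OC(C)(C)C(C)(C)O1 | intermediate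
5 | (S)-2-(hexan-2-yl)-4,4,5,5-tetramethyl-1,3,2-dioxaborolane | CCCC[C@H](C)B1OC(C)(C)C(C)(C)O1 | intermediate
6 | lithium (chloromethyl)[(2S)-hexan-2-yl](pinacolato)borate | [Li+].CCCC[C@H](C)[B-]1(CCl)OC(C)(C)C(C)(C)O1 | intermediate
7 | (R)-4,4,5,5-tetramethyl-2-(2-methylhexyl)-1,3,2-dioxaborolane | CCCC[C@H](C)CB1OC(C)(C)C(C)(C)O1 | intermediate
8 | (S)-1-lithioethyl 2,4,6-triisopropylbenzoate, (−)-sparteine complex | [Li][C@@H](C)OC(=O)c1c(C(C)C)cc(C(C)C)cc1C(C)C | intermediate
9 | lithium [(2R)-2-methylhexyl][(1S)-1-(2,4,6-triisopropylbenzoyloxy)ethyl](pinacolato)borate | [Li+].CCCC[C@H](C)C[B-]1([C@@H](C)OC(=O)c2c(C(C)C)cc(C(C)C)cc2C(C)C)OC(C)(C)C(C)(C)O1 | intermediate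
10 | 4,4,5,5-tetramethyl-2-[(2R,4S)-4-methyloctan-2-yl]-1,3,2-dioxaborolane | CCCC[C@H](C)C[C@@H](C)B1OC(C)(C)C(C)(C)O1 | intermediate
11 | bromomagnesium ethenyl[(2R,4S)-4-methyloctan-2-yl](pinacolato)borate | Br[Mg+].CCCC[C@H](C)C[C@@H](C)[B-]1(C=C)OC(C)(C)C(C)(C)O1 | intermediate
12 | 2-[(3R,5S)-1-iodo-3,5-dimethylnonan-2-yl]-4,4,5,5-tetramethyl-1,3,2-dioxaborolane (C2 epimers) | CCCC[C@H](C)C[C@@H](C)C(CI)B1OC(C)(C)C(C)(C)O1 | intermediate
13 | (3R,5S)-3,5-dimethylnon-1-ene | CCCC[C@H](C)C[C@@H](C)C=C | intermediate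
14 | 2,5-dimethoxyaniline | COc1ccc(OC)c(N)c1 | starting material
15 | acryloyl chloride | C=CC(=O)Cl | starting material
16 | N-(2,5-dimethoxyphenyl)prop-2-enamide | C=CC(=O)Nc1cc(OC)ccc1OC | intermediate
17 | (2E,4R,6S)-N-(2,5-dimethoxyphenyl)-4,6-dimethyldec-2-enamide | CCCC[C@H](C)C[C@@H](C)/C=C/C(=O)Nc1cc(OC)ccc1OC | intermediate
18 | (2E,4R,6S)-N-(6,6-dimethoxy-3-oxocyclohexa-1,4-dien-1-yl)-4,6-dimethyldec-2-enamide | CCCC[C@H](C)C[C@@H](C)/C=C/C(=O)NC1=CC(=O)C=CC1(OC)OC | intermediate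
19 | (2E,4R,6S)-N-[(1R,6S)-5,5-dimethoxy-2-oxo-7-oxabicyclo[4.1.0]hept-3-en-4-yl]-4,6-dimethyldec-2-enamide | CCCC[C@H](C)C[C@@H](C)/C=C/C(=O)NC1=CC(=O)[C@@H]2O[C@@H]2C1(OC)OC | intermediate
20 | 3,3-diethoxyprop-1-yne | C#CC(OCC)OCC | starting material
21 | tributyl[(1E)-3,3-diethoxyprop-1-en-1-yl]stannane | CCCC[Sn](CCCC)(CCCC)/C=C/C(OCC)OCC | intermediate
22 | [(1E)-3,3-diethoxyprop-1-en-1-yl]lithium | [Li]/C=C/C(OCC)OCC | intermediate
23 | (2E,4R,6S)-N-[(1S,5S,6R)-5-[(1E)-3,3-diethoxyprop-1-en-1-yl]-5-hydroxy-2,2-dimethoxy-7-oxabicyclo[4.1.0]hept-3-en-3-yl]-4,6-dimethyldec-2-enamide | CCCC[C@H](C)C[C@@H](C)/C=C/C(=O)NC1=C[C@@](O)(/C=C/C(OCC)OCC)[C@@H]2O[C@@H]2C1(OC)OC | intermediate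
24 | (2E,4R,6S)-N-[(1S,5S,6R)-5-hydroxy-2-oxo-5-[(1E)-3-oxoprop-1-en-1-yl]-7-oxabicyclo[4.1.0]hept-3-en-3-yl]-4,6-dimethyldec-2-enamide | CCCC[C@H](C)C[C@@H](C)/C=C/C(=O)NC1=C[C@@](O)(/C=C/C=O)[C@@H]2O[C@@H]2C1=O | intermediate
25 | cyclopentane-1,3-dione | O=C1CCC(=O)C1 | starting material
26 | 3-hydroxy-2-nitrocyclopent-2-en-1-one | O=C1CCC(O)=C1[N+](=O)[O-] | intermediate
27 | 2-amino-3-hydroxycyclopent-2-en-1-one hydrochloride | Cl.NC1=C(O)CCC1=O | intermediate
28 | triethyl 4-phosphonocrotonate | CCOC(=O)/C=C/CP(=O)(OCC)OCC | starting material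
29 | (2E)-4-(diethoxyphosphoryl)but-2-enoic acid | OC(=O)/C=C/CP(=O)(OCC)OCC | intermediate
30 | diethyl [(2E)-4-[(2-hydroxy-5-oxocyclopent-1-en-1-yl)amino]-4-oxobut-2-en-1-yl]phosphonate | CCOP(=O)(OCC)C/C=C/C(=O)NC1=C(O)CCC1=O | intermediate
31 | trilithium salt (O,N,C-trianion) of 30 | [Li+].[Li+].[Li+].CCOP(=O)(OCC)[CH-]/C=C/C(=O)[N-]C1=C([O-])CCC1=O | intermediate
32 | (2E,4R,6S)-N-[(1S,5S,6R)-5-hydroxy-5-[(1E,3E,5E)-7-[(2-hydroxy-5-oxocyclopent-1-en-1-yl)amino]-7-oxohepta-1,3,5-trien-1-yl]-2-oxo-7-oxabicyclo[4.1.0]hept-3-en-3-yl]-4,6-dimethyldec-2-enamide | CCCC[C@H](C)C[C@@H](C)/C=C/C(=O)NC1=C[C@@](O)(/C=C/C=C/C=C/C(=O)NC2=C(O)CCC2=O)[C@@H]3O[C@@H]3C1=O | intermediate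
33 | (2E,4R,6S)-N-[(3S,4R)-3,4-dihydroxy-3-[(1E,3E,5E)-7-[(2-hydroxy-5-oxocyclopent-1-en-1-yl)amino]-7-oxohepta-1,3,5-trien-1-yl]-6-oxocyclohex-1-en-1-yl]-4,6-dimethyldec-2-enamide (CNP0217472.2) | CCCC[C@H](C)C[C@@H](C)/C=C/C(=O)NC1=C[C@@](O)(/C=C/C=C/C=C/C(=O)NC2=C(O)CCC2=O)[C@H](O)CC1=O | target

**Step count**

Total: 16 steps. Longest linear sequence: 10 steps (1, 2, 3, 4, 6, 7, 8, 10, 15, 16).

**Steps most likely to fail, with fallbacks**

Step 10 (key addition and double hydrolysis). The amide NH consumes reagent, the hindered epoxy ketone may enolise or open instead of adding, and the γ-hydroxy enal must survive the clay hydrolysis. Fallback, setting out from 19 and returning at 24: the three-carbon donor is replaced by a one-carbon acyl anion. 2-Lithio-1,3-dithiane (THF, −78 °C) adds to the ketone of 19 anti to the oxirane to give the dithianyl carbinol F1. MeI/CaCO3 in aqueous MeCN followed by K10 clay frees the aldehyde and the ring ketone to give the α-hydroxy aldehyde F2. A Wittig reaction with (triphenylphosphoranylidene)acetaldehyde (benzene, rt) adds the two missing carbons E-selectively and gives enal 24.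

Step 15 (vinylogous HWE). The reagent is a poorly soluble trianion and 24 carries a free tertiary alcohol, an amide NH and a base-sensitive epoxy enone. Fallback, setting out from 24 and returning at 32: no carbanion is used. Takai iodo-olefination (CrCl2, CHI3, THF, 0 °C) turns the aldehyde into the (1E,3E)-dienyl iodide F3. Heck coupling (Pd(OAc)2, Bu4NCl, K2CO3, DMF, rt) with N-(2-hydroxy-5-oxocyclopent-1-en-1-yl)prop-2-enamide F4, made from 15 and 27 (Et3N, CH2Cl2, 0 °C), then gives 32.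

Step 16 (SmI2 opening). Chemoselectivity between the epoxy enone, the trienamide and the γ-hydroxy enone is not assured, and the β-hydroxy ketone can dehydrate. Fallback, setting out from 32 and returning at 33: polar opening instead of electron transfer. NaI/NaOAc/AcOH in acetone at −20 °C opens the oxirane at C6 by SN2 attack to give the trans α-iodo-β-hydroxy ketone F5. Excess iodide and acid (or Zn dust) then remove the α-iodine reductively and give 33.

**Further compounds**

F1 | step 10 | (2E,4R,6S)-N-[5-(1,3-dithian-2-yl)-5-hydroxy-2,2-dimethoxy-7-oxabicyclo[4.1.0]hept-3-en-3-yl]-4,6-dimethyldec-2-enamide (OH syn to oxirane, ring geometry as in 23) | CCCC[C@H](C)C[C@@H](C)/C=C/C(=O)NC1=C[C@@](O)(C3SCCCS3)[C@@H]2O[C@@H]2C1(OC)OC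
F2 | step 10 | (2E,4R,6S)-N-[5-formyl-5-hydroxy-2-oxo-7-oxabicyclo[4.1.0]hept-3-en-3-yl]-4,6-dimethyldec-2-enamide (OH syn to oxirane, ring geometry as in 24) | CCCC[C@H](C)C[C@@H](C)/C=C/C(=O)NC1=C[C@@](O)(C=O)[C@@H]2O[C@@H]2C1=O
F3 | step 15 | (2E,4R,6S)-N-[5-hydroxy-5-[(1E,3E)-4-iodobuta-1,3-dien-1-yl]-2-oxo-7-oxabicyclo[4.1.0]hept-3-en-3-yl]-4,6-dimethyldec-2-enamide (ring geometry as in 24) | CCCC[C@H](C)C[C@@H](C)/C=C/C(=O)NC1=C[C@@](O)(/C=C/C=C/I)[C@@H]2O[C@@H]2C1=O
F4 | step 15 | N-(2-hydroxy-5-oxocyclopent-1-en-1-yl)prop-2-enamide | C=CC(=O)NC1=C(O)CCC1=O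
F5 | step 16 | (2E,4R,6S)-N-[3,4-dihydroxy-3-[(1E,3E,5E)-7-[(2-hydroxy-5-oxocyclopent-1-en-1-yl)amino]-7-oxohepta-1,3,5-trien-1-yl]-5-iodo-6-oxocyclohex-1-en-1-yl]-4,6-dimethyldec-2-enamide (iodine trans to the adjacent OH, diol as in 33) | CCCC[C@H](C)C[C@@H](C)/C=C/C(=O)NC1=C[C@@](O)(/C=C/C=C/C=C/C(=O)NC2=C(O)CCC2=O)[C@H](O)[C@@H](I)C1=O
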